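The C3 oxygen and the central carbon of the C2 isopropenyl group sit cis on the C2–C3 bond of the dihydrofuran ring; joined together they form an oxetane fused across C2–C3. That oxetane is disconnected by an intramolecular Paternò–Büchi reaction, which should form C3–C2 and O–CMe2 in one operation, closing the dihydrofuran and oxetane rings and fixing the cis relationship through the four/five ring fusion. The precursor is a benzaldehyde with an ortho 2-methylprop-1-enyl ether, two methoxy groups and the acetyl group masked as a dioxolane. Regioselective oxetane opening, lipase resolution and angeloylation complete the route.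

Key step: step 4

Assumption: in step 6 the lipase is taken to follow the usual size rule for secondary alcohols with the fused aryl ring as the large substituent, so the (2S,3S)-alcohol is acetylated and the (2R,3R)-alcohol is left; racemic 8, 9 and 10 are drawn as the enantiomer that is carried on.

Remark: the acetyl carbon is introduced through a C5 bromide of salicylaldehyde 1, where every directing group points to one position, because direct acylation of 2,3-dimethoxyphenol can go ortho or para to the hydroxyl. The ketal is then made by a Heck reaction that never exposes the free aldehyde to a diol and acid.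

Step 1
Reactants: 1 2-hydroxy-3,4-dimethoxybenzaldehyde
Product: 2 5-bromo-2-hydroxy-3,4-dimethoxybenzaldehyde
Conditions: NBS, MeCN, 0 °C → rt
Reagents that add atoms: N-bromosuccinimide, O=C1CCC(=O)N1Br
Why: Electrophilic aromatic bromination goes to C5 because the hydroxyl (para), the 4-methoxy group (ortho) and the formyl group (meta) all direct there and both positions ortho to the hydroxyl are blocked.

Step 2
Reactants: 2 5-bromo-2-hydroxy-3,4-dimethoxybenzaldehyde; 3 (2-methylprop-1-en-1-yl)boronic acid
Product: 4 5-bromo-3,4-dimethoxy-2-[(2-methylprop-1-en-1-yl)oxy]benzaldehyde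
Conditions: Cu(OAc)2 (2 equiv), pyridine, 4 Å MS, CH2Cl2, rt
Reagents that add atoms: none
Why: Chan–Lam oxidative C–O coupling of a phenol with an alkenylboronic acid at divalent copper runs at room temperature, where the aryl bromide and the aldehyde are inert, and the symmetrical dimethyl terminus leaves no alkene geometry to control.

Step 3
Reactants: 4 5-bromo-3,4-dimethoxy-2-[(2-methylprop-1-en-1-yl)oxy]benzaldehyde; 5 2-(ethenyloxy)ethan-1-ol
Product: 7 3,4-dimethoxy-5-(2-methyl-1,3-dioxolan-2-yl)-2-[(2-methylprop-1-en-1-yl)oxy]benzaldehyde, via 1-(2-hydroxyethoxy)vinyl arene 6 (not isolated)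
Conditions: Pd(OAc)2 (5 mol %), dppp (10 mol %), K2CO3, DMF–H2O, 90 °C; crude stirred with PPTS (cat.), CH2Cl2, rt to complete ring closure
Reagents that add atoms: none
Why: Heck arylation of a hydroxyalkyl vinyl ether by the cationic dppp–palladium pathway is selective for the internal carbon, and the pendant hydroxyl then adds to the new 1-arylvinyl ether to give the cyclic ketal directly, so the acetyl group arrives already protected while the aldehyde stays free.

Step 4
Reactants: 7 3,4-dimethoxy-5-(2-methyl-1,3-dioxolan-2-yl)-2-[(2-methylprop-1-en-1-yl)oxy]benzaldehyde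
Product: 8 rac-(2aS,7bR)-4,5-dimethoxy-2,2-dimethyl-6-(2-methyl-1,3-dioxolan-2-yl)-2a,7b-dihydro-2H-oxeto[3,2-b][1]benzofuran (cis-fused oxetane on C2–C3 of the dihydrobenzofuran; oxetane O on C3 and CMe2 on C2)
Conditions: hν (350 nm, Pyrex), degassed benzene (5 mM), rt
Reagents that add atoms: none
Why: Excitation of the aryl aldehyde and intersystem crossing give a triplet whose electrophilic oxygen adds to the nucleophilic dimethyl-substituted β-carbon of the tethered enol ether, and the 1,4-biradical (benzylic radical at C3, oxygen-stabilised radical at C2) recombines after spin inversion. The closest known reaction type is the Paternò–Büchi reaction of aromatic aldehydes with enol ethers to 3-alkoxyoxetanes, here run intramolecularly as with other alkene-tethered carbonyl compounds. The oxetane closes by stepwise [2+2] addition (O–CMe2, then C3–C2), and the same C3–C2 bond closes the dihydrofuran ring as a five-membered closure set by the three-atom C3a–C7a–O1 tether (straight, not crossed, addition). C2 and C3 are formed together and can only be cis, because a four-membered ring fuses to a five-membered ring in no other way; the absolute sense is uncontrolled, so the racemate forms. The step needs regioselectivity (O to CMe2, C to C2), secured by enol-ether polarity and by the tether, for which the crossed mode would demand a bridged oxetane, and chemoselectivity, secured by the lack of an easily abstracted hydrogen, the ketal in place of a second carbonyl chromophore and irradiation where the product does not absorb. The 7-methoxy group next to the enol ether twists the alkene out of the arene plane and over the formyl group.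

Step 5
Reactants: 8 rac-(2aS,7bR)-4,5-dimethoxy-2,2-dimethyl-6-(2-methyl-1,3-dioxolan-2-yl)-2a,7b-dihydro-2H-oxeto[3,2-b][1]benzofuran
Product: 10 rac-1-[(2R,3R)-3-hydroxy-6,7-dimethoxy-2-(prop-1-en-2-yl)-2,3-dihydro-1-benzofuran-5-yl]ethan-1-one (cis racemate), via ketal alcohol 9 (not isolated)
Conditions: Et2Al(TMP) (from TMPH, n-BuLi, Et2AlCl; 4 equiv), toluene, 0 °C → rt; then 0.5 M aq HCl, THF, 0 °C
Reagents that add atoms: water, O
Why: Base-mediated isomerisation of an oxetane to a homoallylic alcohol, here by the aluminium amide that binds the Lewis-basic oxetane oxygen and removes a syn methyl proton through a six-membered array (as in the aluminium-amide isomerisation of epoxides to allylic alcohols), cleaves only O–CMe2 because the ring hydrogen at C2 cannot become syn-periplanar to either C–O bond, so C3–O and the cis configuration are untouched, and the dilute acid then frees the ketone (also from any 1-arylvinyl ether the reagent may make from the ketal).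

Step 6
Reactants: 10 rac-1-[(2R,3R)-3-hydroxy-6,7-dimethoxy-2-(prop-1-en-2-yl)-2,3-dihydro-1-benzofuran-5-yl]ethan-1-one
Product: 11 1-[(2R,3R)-3-hydroxy-6,7-dimethoxy-2-(prop-1-en-2-yl)-2,3-dihydro-1-benzofuran-5-yl]ethan-1-one (single enantiomer)
Conditions: Burkholderia cepacia lipase (immobilised), vinyl acetate, MTBE, 35 °C, stopped near 55% conversion
Reagents that add atoms: none
Why: Lipase-catalysed kinetic resolution by irreversible transesterification of a cyclic benzylic secondary alcohol should acetylate the (2S,3S)-enantiomer and leave the (2R,3R)-alcohol, whose two stereocentres are not touched, and running past half conversion raises the purity of the alcohol left behind.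

Step 7
Reactants: 11 1-[(2R,3R)-3-hydroxy-6,7-dimethoxy-2-(prop-1-en-2-yl)-2,3-dihydro-1-benzofuran-5-yl]ethan-1-one; 12 angelic acid, (2Z)-2-methylbut-2-enoic acid
Product: 14 (2R,3R)-5-acetyl-6,7-dimethoxy-2-(prop-1-en-2-yl)-2,3-dihydro-1-benzofuran-3-yl (2Z)-2-methylbut-2-enoate (target), via angelic 2,4,6-trichlorobenzoic anhydride 13 (not isolated)
Conditions: 2,4,6-Cl3C6H2COCl, Et3N, toluene, rt; then 11, 75 °C (no DMAP)
Reagents that add atoms: none
Why: Yamaguchi-type mixed-anhydride acylation without a nucleophilic catalyst delivers the less hindered angeloyl group to the alcohol without Z to E isomerisation to the tiglate, and acylation at oxygen leaves the C3–O bond and both stereocentres unchanged.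

Compound list
1 | 2-hydroxy-3,4-dimethoxybenzaldehyde | COc1ccc(C=O)c(O)c1OC | starting material
2 | 5-bromo-2-hydroxy-3,4-dimethoxybenzaldehyde | COc1c(Br)cc(C=O)c(O)c1OC | intermediate
3 | (2-methylprop-1-en-1-yl)boronic acid | CC(C)=CB(O)O | starting material
4 | 5-bromo-3,4-dimethoxy-2-[(2-methylprop-1-en-1-yl)oxy]benzaldehyde | CC(C)=COc1c(C=O)cc(Br)c(OC)c1OC | intermediate
5 | 2-(ethenyloxy)ethan-1-ol (ethylene glycol monovinyl ether) | C=COCCO | starting material
6 | 5-[1-(2-hydroxyethoxy)ethenyl]-3,4-dimethoxy-2-[(2-methylprop-1-en-1-yl)oxy]benzaldehyde | CC(C)=COc1c(C=O)cc(C(=C)OCCO)c(OC)c1OC | intermediate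
7 | 3,4-dimethoxy-5-(2-methyl-1,3-dioxolan-2-yl)-2-[(2-methylprop-1-en-1-yl)oxy]benzaldehyde | CC(C)=COc1c(C=O)cc(C2(C)OCCO2)c(OC)c1OC | intermediate
8 | rac-(2aS,7bR)-4,5-dimethoxy-2,2-dimethyl-6-(2-methyl-1,3-dioxolan-2-yl)-2a,7b-dihydro-2H-oxeto[3,2-b][1]benzofuran (racemate, needed enantiomer drawn) | CC1(C)O[C@@H]2c3cc(C4(C)OCCO4)c(OC)c(OC)c3O[C@H]12 | intermediate
9 | rac-(2R,3R)-6,7-dimethoxy-5-(2-methyl-1,3-dioxolan-2-yl)-2-(prop-1-en-2-yl)-2,3-dihydro-1-benzofuran-3-ol (cis; racemate, needed enantiomer drawn) | C=C(C)[C@H]1Oc2c(cc(C3(C)OCCO3)c(OC)c2OC)[C@H]1O | intermediate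
10 | rac-1-[(2R,3R)-3-hydroxy-6,7-dimethoxy-2-(prop-1-en-2-yl)-2,3-dihydro-1-benzofuran-5-yl]ethan-1-one (cis; racemate, needed enantiomer drawn) | C=C(C)[C@H]1Oc2c(cc(C(C)=O)c(OC)c2OC)[C@H]1O | intermediate
11 | 1-[(2R,3R)-3-hydroxy-6,7-dimethoxy-2-(prop-1-en-2-yl)-2,3-dihydro-1-benzofuran-5-yl]ethan-1-one (single enantiomer) | C=C(C)[C@H]1Oc2c(cc(C(C)=O)c(OC)c2OC)[C@H]1O | intermediate
12 | angelic acid, (2Z)-2-methylbut-2-enoic acid | C/C=C(/C)C(=O)O | starting material
13 | (2Z)-2-methylbut-2-enoic 2,4,6-trichlorobenzoic anhydride | C/C=C(/C)C(=O)OC(=O)c1c(Cl)cc(Cl)cc1Cl | intermediate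
14 | (2R,3R)-5-acetyl-6,7-dimethoxy-2-(prop-1-en-2-yl)-2,3-dihydro-1-benzofuran-3-yl (2Z)-2-methylbut-2-enoate | C=C(C)[C@H]1Oc2c(cc(C(C)=O)c(OC)c2OC)[C@H]1OC(=O)/C(C)=C\C | target

Total step count: 7
Longest linear sequence: 7 steps (1 → 14)

Steps most likely to fail

1. Step 4. The lowest triplet of the alkoxy-rich aldehyde may react sluggishly. The excited carbonyl may also abstract an allylic methyl hydrogen or add in the crossed sense instead of closing the fused oxetane. The fallback keeps a photochemical ring closure but changes the bond-forming event to hydrogen abstraction, and it gives up the stereocontrol of the ring fusion.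
   - It sets out from 2. Heck ketalisation with 5 under the step 3 conditions, on the phenoxide, should give 2-hydroxy-3,4-dimethoxy-5-(2-methyl-1,3-dioxolan-2-yl)benzaldehyde F1, carried on as its potassium salt without acidification.
   - O-Alkylation with 3-chloro-2-methylprop-1-ene (K2CO3, DMF, 60 °C) should give 3,4-dimethoxy-5-(2-methyl-1,3-dioxolan-2-yl)-2-[(2-methylprop-2-en-1-yl)oxy]benzaldehyde F2.
   - Irradiation (350 nm, degassed benzene) should then bring about a Norrish–Yang cyclisation: the excited aldehyde abstracts a δ-hydrogen from the allylic OCH2 group and the 1,5-biradical closes at the oxygen-bearing carbon.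
   - The product would be the 3-hydroxy-2-isopropenyl dihydrobenzofuran as a cis and trans pair. The cis isomer is 9, where the fallback comes back to the route for the acid treatment of step 5. The trans isomer, rac-(2S,3R)-6,7-dimethoxy-5-(2-methyl-1,3-dioxolan-2-yl)-2-(prop-1-en-2-yl)-2,3-dihydro-1-benzofuran-3-ol F3, is removed by chromatography.

2. Step 5. Binding of the aluminium reagent may ionise the benzylic C3–O bond, which would lead on to aromatisation to a benzofuran, or the oxetane may stay inert at temperatures the other groups tolerate.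
   - The fallback sets out from 8 and uses a purely anionic syn-elimination with the LiN(i-Pr)2/KOt-Bu superbase (THF, −50 °C), a known way to isomerise oxetanes to homoallylic alcohols without a Lewis acid.
   - It should give 9 directly, where it comes back to the route; the dilute-acid treatment of step 5 then gives 10. It makes no compound outside the list (F0).

3. Step 6. Acylation may be slow at the hindered cis alcohol, weakly enantioselective, or may favour the other enantiomer.
   - The fallback sets out from 10 and replaces the enzyme by covalent diastereomer formation: esterification with (2S)-2-methoxy-2-phenylacetic acid (DCC, DMAP, CH2Cl2, 0 °C).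
   - This should give (2R,3R)-5-acetyl-6,7-dimethoxy-2-(prop-1-en-2-yl)-2,3-dihydro-1-benzofuran-3-yl (2S)-2-methoxy-2-phenylacetate F4 and (2S,3S)-5-acetyl-6,7-dimethoxy-2-(prop-1-en-2-yl)-2,3-dihydro-1-benzofuran-3-yl (2S)-2-methoxy-2-phenylacetate F5.
   - These are separated by chromatography or crystallisation and assigned by crystallography. Methanolysis of F4 (K2CO3, MeOH, 0 °C) comes back to the route at 11.

Further compounds
F1 | step 4 | 2-hydroxy-3,4-dimethoxy-5-(2-methyl-1,3-dioxolan-2-yl)benzaldehyde | COc1c(C2(C)OCCO2)cc(C=O)c(O)c1OC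
F2 | step 4 | 3,4-dimethoxy-5-(2-methyl-1,3-dioxolan-2-yl)-2-[(2-methylprop-2-en-1-yl)oxy]benzaldehyde | C=C(C)COc1c(C=O)cc(C2(C)OCCO2)c(OC)c1OC
F3 | step 4 | rac-(2S,3R)-6,7-dimethoxy-5-(2-methyl-1,3-dioxolan-2-yl)-2-(prop-1-en-2-yl)-2,3-dihydro-1-benzofuran-3-ol | C=C(C)[C@@H]1Oc2c(cc(C3(C)OCCO3)c(OC)c2OC)[C@H]1O
F0 | step 5 | none | none
F4 | step 6 | (2R,3R)-5-acetyl-6,7-dimethoxy-2-(prop-1-en-2-yl)-2,3-dihydro-1-benzofuran-3-yl (2S)-2-methoxy-2-phenylacetate | C=C(C)[C@H]1Oc2c(cc(C(C)=O)c(OC)c2OC)[C@H]1OC(=O)[C@@H](OC)c1ccccc1
F5 | step 6 | (2S,3S)-5-acetyl-6,7-dimethoxy-2-(prop-1-en-2-yl)-2,3-dihydro-1-benzofuran-3-yl (2S)-2-methoxy-2-phenylacetate | C=C(C)[C@@H]1Oc2c(cc(C(C)=O)c(OC)c2OC)[C@@H]1OC(=O)[C@@H](OC)c1ccccc1
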